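**Retrosynthetic overview**

1. The strategy rests on ring A, a fully differentiated benzene (C4a, C5–OH, C6–H, C7–O, C8–prenyl, C8a) fused to pyranone ring C. It is cut into the C4a=C8a bond of a preformed 2-aryl-4-pyranone, a ketene unit (C8 and C5) and the two carbons of (triisopropylsilyloxy)acetylene (C6, C7), so the prenyl position follows from connectivity.
2. The ketene comes from a 6-(α-diazoacyl)-4-pyranone by photochemical Wolff rearrangement, the diazo ketone from the homoprenyl ketone by detrifluoroacetylative diazo transfer, and the ketone from a pyranone Weinreb amide and homoprenylmagnesium bromide.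
3. Ring C is made from the ring B methyl ketone by two Claisen-type acylations (acetyl, then oxalyl) and acid cyclodehydration.
4. The 2,2-dimethylchromene ring on ring B comes from 3,4-dihydroxyacetophenone by O-propargylation and a thermal propargyl Claisen cascade.
5. Order of ring formation: chromene ring, pyranone ring C, ring A; fluoride then frees the two phenols.

Key step: step 10

Assumption: the target has no stereocenter, and (triisopropylsilyloxy)acetylene is treated as not purchasable and is made in step 9 by the usual acetylide oxidation and O-silylation.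

**Route**

Step 1
Reactants: 1 3,4-dihydroxyacetophenone; 2 3-chloro-3-methylbut-1-yne
Product: 3 1-[3-hydroxy-4-(2-methylbut-3-yn-2-yloxy)phenyl]ethanone
Conditions: 2 (1.3 equiv), K2CO3 (1.1 equiv), KI, CuI (cat.), acetone, 55 °C, Ar
Reagents that add atoms: none
Why: Copper-assisted Williamson-type O-alkylation with the tertiary propargylic chloride should occur at the 4-OH, which is the more acidic phenol (para to the acetyl group) and is the one deprotonated by a single equivalent of base.

Step 2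
Reactants: 3 1-[3-hydroxy-4-(2-methylbut-3-yn-2-yloxy)phenyl]ethanone
Product: 4 1-[4-(2-methylbut-3-yn-2-yloxy)-3-(triisopropylsilyloxy)phenyl]ethanone
Conditions: i-Pr3SiCl, imidazole, DMF, 40 °C
Reagents that add atoms: chlorotriisopropylsilane, CC(C)[Si](Cl)(C(C)C)C(C)C
Why: Silylation of the remaining phenol gives a bulky aryl silyl ether that should withstand the heating, amide bases and organometallic reagents of the later steps and leaves with fluoride at the end.

Step 3
Reactants: 4 1-[4-(2-methylbut-3-yn-2-yloxy)-3-(triisopropylsilyloxy)phenyl]ethanone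
Product: 5 1-[2,2-dimethyl-8-(triisopropylsilyloxy)-2H-chromen-6-yl]ethanone
Conditions: PhNEt2, 185 °C
Reagents that add atoms: none
Why: Aromatic propargyl Claisen rearrangement to the only free ortho position, followed by 1,5-hydrogen shift and oxa-6π electrocyclisation, is the standard thermal route from aryl 1,1-dimethylpropargyl ethers to 2,2-dimethyl-2H-chromenes.

Step 4
Reactants: 5 1-[2,2-dimethyl-8-(triisopropylsilyloxy)-2H-chromen-6-yl]ethanone; 6 1-acetyl-1H-benzotriazole
Product: 7 1-[2,2-dimethyl-8-(triisopropylsilyloxy)-2H-chromen-6-yl]butane-1,3-dione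
Conditions: 6 (1.3 equiv), MgBr2·OEt2, i-Pr2NEt, CH2Cl2, 23 °C; aq. HCl work-up
Reagents that add atoms: none
Why: Crossed Claisen condensation by soft enolisation (C-acylation of the magnesium enolate of the methyl ketone) should give the 1,3-diketone as its magnesium chelate without any alkoxide that could attack the aryl silyl ether.

Step 5
Reactants: 7 1-[2,2-dimethyl-8-(triisopropylsilyloxy)-2H-chromen-6-yl]butane-1,3-dione; 8 diethyl oxalate
Product: 10 ethyl 6-[2,2-dimethyl-8-(triisopropylsilyloxy)-2H-chromen-6-yl]-4-oxo-4H-pyran-2-carboxylate, via triketo ester 9 (not isolated)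
Conditions: LiN(i-Pr)2 (3 equiv), THF, −78 → 0 °C; 8, −78 → 0 °C; aq. HCl; then TsOH·H2O (cat.), toluene, 70 °C
Reagents that add atoms: none
Why: The 1,3-diketone dianion reacts at its terminal carbon with diethyl oxalate (Claisen condensation) and the resulting 1,3,5-tricarbonyl compound cyclodehydrates under acid catalysis to the 4-pyranone, which is the classical route to 6-aryl-4-oxo-4H-pyran-2-carboxylates.

Step 6
Reactants: 10 ethyl 6-[2,2-dimethyl-8-(triisopropylsilyloxy)-2H-chromen-6-yl]-4-oxo-4H-pyran-2-carboxylate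
Product: 11 6-[2,2-dimethyl-8-(triisopropylsilyloxy)-2H-chromen-6-yl]-N-methoxy-N-methyl-4-oxo-4H-pyran-2-carboxamide
Conditions: MeNH(OMe)·HCl, AlMe3, CH2Cl2, 0 → 23 °C
Reagents that add atoms: N,O-dimethylhydroxylamine hydrochloride, CNOC.Cl
Why: Aminolysis of the activated ester by the aluminium amide formed from AlMe3 and the amine hydrochloride (Weinreb amidation) is mild enough for the pyranone, the chromene and the silyl ether.

Step 7
Reactants: 11 6-[2,2-dimethyl-8-(triisopropylsilyloxy)-2H-chromen-6-yl]-N-methoxy-N-methyl-4-oxo-4H-pyran-2-carboxamide; 12 5-bromo-2-methylpent-2-ene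
Product: 14 2-[2,2-dimethyl-8-(triisopropylsilyloxy)-2H-chromen-6-yl]-6-(5-methylhex-4-enoyl)-4H-pyran-4-one, via homoprenyl Grignard reagent 13 (not isolated)
Conditions: 12, Mg, THF, 40 °C; then 11, THF, −78 → −40 °C; aq. NH4Cl
Reagents that add atoms: magnesium, [Mg] (in 13 only)
Why: Grignard addition to a Weinreb amide stops at the chelated tetrahedral intermediate and releases the ketone only on quench, and at −78 °C the amide on the electron-poor ring should react well before the weakly electrophilic vinylogous ester carbonyl of the pyranone.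

Step 8
Reactants: 14 2-[2,2-dimethyl-8-(triisopropylsilyloxy)-2H-chromen-6-yl]-6-(5-methylhex-4-enoyl)-4H-pyran-4-one
Product: 16 6-(2-diazo-5-methylhex-4-enoyl)-2-[2,2-dimethyl-8-(triisopropylsilyloxy)-2H-chromen-6-yl]-4H-pyran-4-one, via trifluoroacetyl ketone 15 (not isolated)
Conditions: LiN(SiMe3)2, THF, −78 °C; CF3CO2CH2CF3; then MsN3, Et3N, H2O, MeCN, 23 °C
Reagents that add atoms: 2,2,2-trifluoroethyl trifluoroacetate, O=C(OCC(F)(F)F)C(F)(F)F (the trifluoroacetyl group of 15 only); methanesulfonyl azide, CS(=O)(=O)N=[N+]=[N-]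
Why: Detrifluoroacetylative diazo transfer (a Regitz-type deacylative diazo transfer) works because the only enolisable position is trifluoroacetylated and the activated 1,3-dicarbonyl compound then takes the diazo group from the sulfonyl azide while the trifluoroacetyl group leaves as the sulfonamide.

Step 9
Reactants: 17 acetylene
Product: 20 (triisopropylsilyloxy)acetylene, via lithium acetylide 18 (not isolated), via lithium ethynolate 19 (not isolated)
Conditions: n-BuLi, THF, −78 °C; t-BuOOLi (from t-BuOOH and LiN(SiMe3)2), −78 → −30 °C; i-Pr3SiOTf, −78 → 0 °C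
Reagents that add atoms: n-butyllithium, [Li]CCCC (the lithium of 18 and 19 only); tert-butyl hydroperoxide, CC(C)(C)OO; triisopropylsilyl trifluoromethanesulfonate, CC(C)[Si](OS(=O)(=O)C(F)(F)F)(C(C)C)C(C)C
Why: Oxidation of a lithium acetylide by lithium tert-butyl peroxide to the lithium ynolate and O-silylation with a bulky silyl triflate is the established route from terminal alkynes to siloxyalkynes, and the bulk of the triisopropylsilyl group favours attack at oxygen over carbon.

Step 10
Reactants: 16 6-(2-diazo-5-methylhex-4-enoyl)-2-[2,2-dimethyl-8-(triisopropylsilyloxy)-2H-chromen-6-yl]-4H-pyran-4-one; 20 (triisopropylsilyloxy)acetylene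
Product: 24 5-hydroxy-2-[2,2-dimethyl-8-(triisopropylsilyloxy)-2H-chromen-6-yl]-8-(3-methylbut-2-en-1-yl)-7-(triisopropylsilyloxy)-4H-chromen-4-one, via ketene 21 (not isolated), via cyclobutenone 22 (not isolated), via dienylketene 23 (not isolated)
Conditions: 20 (3 equiv), ClCH2CH2Cl (degassed, 0.02 M), LEDs 420–450 nm, 20 °C; then 80 °C, dark
Reagents that add atoms: none
Why: Light expels N2 from 16 and the pyranonyl group shifts to the carbene carbon (Wolff rearrangement, C8–C8a) to give ketene 21, which adds to the electron-rich alkyne 20 in a [2+2] cycloaddition (C5–C6 and C7–C8) to give cyclobutenone 22. Warming opens 22 by 4π electrocyclic cleavage to dienylketene 23, and 6π electrocyclic closure onto the pyranone carbon next to the ketene-bearing position (C4a–C5) followed by enolisation should give the chelated phenol 24; ring A is thus closed by a 6π electrocyclisation and no stereocenter is formed. The closest known reaction type is the Danheiser benzannulation of alkenyl and heteroaryl α-diazo ketones with siloxyalkynes, applied here to a 4-pyranonyl diazo ketone. Two selectivities are needed: the orientation of the [2+2], secured by the polarity of 20 (its CH terminus is the nucleophile and bonds to the ketene carbonyl carbon, so C–OSi ends next to the prenyl-bearing carbon), and the site of the 6π closure, secured because the other neighbour of C8a is the ring oxygen. The unproductive geometric isomer of 23 can return to 22 and reopen, and irradiation at 420–450 nm, where only the diazo ketone should absorb, is chosen to spare the chromene and the product.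

Step 11
Reactants: 24 5-hydroxy-2-[2,2-dimethyl-8-(triisopropylsilyloxy)-2H-chromen-6-yl]-8-(3-methylbut-2-en-1-yl)-7-(triisopropylsilyloxy)-4H-chromen-4-one
Product: 25 5,7-dihydroxy-2-(8-hydroxy-2,2-dimethyl-2H-chromen-6-yl)-8-(3-methylbut-2-en-1-yl)-4H-chromen-4-one (CNP0256598.0)
Conditions: Bu4NF, THF, 0 → 23 °C; aq. NH4Cl
Reagents that add atoms: none
Why: Fluoride cleaves both aryl silyl ethers (desilylation) under non-acidic conditions that cannot cyclise the 7-OH onto the 8-prenyl group or affect the chromene.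

**Compound list**

1 | 3,4-dihydroxyacetophenone | CC(=O)c1ccc(O)c(O)c1 | starting material
2 | 3-chloro-3-methylbut-1-yne | CC(C)(Cl)C#C | starting material
3 | 1-[3-hydroxy-4-(2-methylbut-3-yn-2-yloxy)phenyl]ethanone | CC(=O)c1ccc(OC(C)(C)C#C)c(O)c1 | intermediate
4 | 1-[4-(2-methylbut-3-yn-2-yloxy)-3-(triisopropylsilyloxy)phenyl]ethanone | CC(=O)c1ccc(OC(C)(C)C#C)c(O[Si](C(C)C)(C(C)C)C(C)C)c1 | intermediate
5 | 1-[2,2-dimethyl-8-(triisopropylsilyloxy)-2H-chromen-6-yl]ethanone | CC(=O)c1cc(O[Si](C(C)C)(C(C)C)C(C)C)c2c(c1)C=CC(C)(C)O2 | intermediate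
6 | 1-acetyl-1H-benzotriazole | CC(=O)n1nnc2ccccc21 | starting material
7 | 1-[2,2-dimethyl-8-(triisopropylsilyloxy)-2H-chromen-6-yl]butane-1,3-dione | CC(=O)CC(=O)c1cc(O[Si](C(C)C)(C(C)C)C(C)C)c2c(c1)C=CC(C)(C)O2 | intermediate
8 | diethyl oxalate | CCOC(=O)C(=O)OCC | starting material
9 | ethyl 6-[2,2-dimethyl-8-(triisopropylsilyloxy)-2H-chromen-6-yl]-2,4,6-trioxohexanoate (not isolated) | CCOC(=O)C(=O)CC(=O)CC(=O)c1cc(O[Si](C(C)C)(C(C)C)C(C)C)c2c(c1)C=CC(C)(C)O2 | intermediate
10 | ethyl 6-[2,2-dimethyl-8-(triisopropylsilyloxy)-2H-chromen-6-yl]-4-oxo-4H-pyran-2-carboxylate | CCOC(=O)c1cc(=O)cc(-c2cc(O[Si](C(C)C)(C(C)C)C(C)C)c3c(c2)C=CC(C)(C)O3)o1 | intermediate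
11 | 6-[2,2-dimethyl-8-(triisopropylsilyloxy)-2H-chromen-6-yl]-N-methoxy-N-methyl-4-oxo-4H-pyran-2-carboxamide | CON(C)C(=O)c1cc(=O)cc(-c2cc(O[Si](C(C)C)(C(C)C)C(C)C)c3c(c2)C=CC(C)(C)O3)o1 | intermediate
12 | 5-bromo-2-methylpent-2-ene | CC(C)=CCCBr | starting material
13 | (4-methylpent-3-en-1-yl)magnesium bromide (not isolated) | CC(C)=CCC[Mg]Br | intermediate
14 | 2-[2,2-dimethyl-8-(triisopropylsilyloxy)-2H-chromen-6-yl]-6-(5-methylhex-4-enoyl)-4H-pyran-4-one | CC(C)=CCCC(=O)c1cc(=O)cc(-c2cc(O[Si](C(C)C)(C(C)C)C(C)C)c3c(c2)C=CC(C)(C)O3)o1 | intermediate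
15 | 2-[2,2-dimethyl-8-(triisopropylsilyloxy)-2H-chromen-6-yl]-6-[5-methyl-2-(trifluoroacetyl)hex-4-enoyl]-4H-pyran-4-one (racemic, largely enolised, not isolated) | CC(C)=CCC(C(=O)C(F)(F)F)C(=O)c1cc(=O)cc(-c2cc(O[Si](C(C)C)(C(C)C)C(C)C)c3c(c2)C=CC(C)(C)O3)o1 | intermediate
16 | 6-(2-diazo-5-methylhex-4-enoyl)-2-[2,2-dimethyl-8-(triisopropylsilyloxy)-2H-chromen-6-yl]-4H-pyran-4-one | CC(C)=CCC(=[N+]=[N-])C(=O)c1cc(=O)cc(-c2cc(O[Si](C(C)C)(C(C)C)C(C)C)c3c(c2)C=CC(C)(C)O3)o1 | intermediate
17 | acetylene | C#C | starting material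
18 | lithium acetylide (not isolated) | [Li]C#C | intermediate
19 | lithium ethynolate (not isolated) | [Li]OC#C | intermediate
20 | (triisopropylsilyloxy)acetylene | C#CO[Si](C(C)C)(C(C)C)C(C)C | intermediate
21 | 2-{6-[2,2-dimethyl-8-(triisopropylsilyloxy)-2H-chromen-6-yl]-4-oxo-4H-pyran-2-yl}-5-methylhexa-1,4-dien-1-one, the (pyranonyl)(prenyl)ketene (not isolated) | CC(C)=CCC(=C=O)c1cc(=O)cc(-c2cc(O[Si](C(C)C)(C(C)C)C(C)C)c3c(c2)C=CC(C)(C)O3)o1 | intermediate
22 | 4-{6-[2,2-dimethyl-8-(triisopropylsilyloxy)-2H-chromen-6-yl]-4-oxo-4H-pyran-2-yl}-4-(3-methylbut-2-en-1-yl)-3-(triisopropylsilyloxy)cyclobut-2-en-1-one (racemic, not isolated) | CC(C)=CCC1(C(=O)C=C1O[Si](C(C)C)(C(C)C)C(C)C)c1cc(=O)cc(-c2cc(O[Si](C(C)C)(C(C)C)C(C)C)c3c(c2)C=CC(C)(C)O3)o1 | intermediate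
23 | 4-{6-[2,2-dimethyl-8-(triisopropylsilyloxy)-2H-chromen-6-yl]-4-oxo-4H-pyran-2-yl}-7-methyl-3-(triisopropylsilyloxy)octa-1,3,6-trien-1-one, the dienylketene with ketenyl and pyranonyl groups cis (not isolated) | O=C=C\C(O[Si](C(C)C)(C(C)C)C(C)C)=C(\CC=C(C)C)c1cc(=O)cc(-c2cc(O[Si](C(C)C)(C(C)C)C(C)C)c3c(c2)C=CC(C)(C)O3)o1 | intermediate
24 | 5-hydroxy-2-[2,2-dimethyl-8-(triisopropylsilyloxy)-2H-chromen-6-yl]-8-(3-methylbut-2-en-1-yl)-7-(triisopropylsilyloxy)-4H-chromen-4-one | CC(C)=CCc1c(O[Si](C(C)C)(C(C)C)C(C)C)cc(O)c2c(=O)cc(-c3cc(O[Si](C(C)C)(C(C)C)C(C)C)c4c(c3)C=CC(C)(C)O4)oc12 | intermediate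
25 | 5,7-dihydroxy-2-(8-hydroxy-2,2-dimethyl-2H-chromen-6-yl)-8-(3-methylbut-2-en-1-yl)-4H-chromen-4-one (CNP0256598.0) | CC(C)=CCc1c(O)cc(O)c2c(=O)cc(-c3cc(O)c4c(c3)C=CC(C)(C)O4)oc12 | target

**Step count**

Total: 11 steps. Longest linear sequence: 10 steps (steps 1–8, 10 and 11); step 9 makes the alkyne partner.

**Steps most likely to fail**

1. Step 10 (benzannulation).
- What may go wrong: a 1,2-hydrogen shift of the alkyl-substituted carbene may compete with the Wolff shift. The ketene may be captured by the product phenol or by traces of water instead of by the alkyne. The chromene may undergo photochemical ring opening. The dienylketene may undergo intramolecular [2+2] addition to the prenyl double bond. The 6π closure onto the pyranone may be slow.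
- Fallback (sets out from 2, returns at 25): ring C is closed last by the classical chalcone route.
  - 2 alkylates commercial 3,4-dihydroxybenzaldehyde (K2CO3, KI, CuI, acetone) to 3-hydroxy-4-(2-methylbut-3-yn-2-yloxy)benzaldehyde F1, which should rearrange in PhNEt2 at 185 °C to 8-hydroxy-2,2-dimethyl-2H-chromene-6-carbaldehyde F2.
  - Commercial 2,4,6-trihydroxyacetophenone is C-prenylated (prenyl bromide, DBU, THF) to 1-[2,4,6-trihydroxy-3-(3-methylbut-2-en-1-yl)phenyl]ethanone F3 and protected (MeOCH2Cl, i-Pr2NEt) as 1-[2-hydroxy-4,6-bis(methoxymethoxy)-3-(3-methylbut-2-en-1-yl)phenyl]ethanone F4; the hydrogen-bonded hydroxyl next to the prenyl group should stay free.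
  - Claisen–Schmidt condensation of F4 with F2 (KOH, EtOH) should give (E)-1-[2-hydroxy-4,6-bis(methoxymethoxy)-3-(3-methylbut-2-en-1-yl)phenyl]-3-(8-hydroxy-2,2-dimethyl-2H-chromen-6-yl)prop-2-en-1-one F5.
  - Oxidative cyclisation (catalytic I2, DMSO, 110 °C) should give 2-(8-hydroxy-2,2-dimethyl-2H-chromen-6-yl)-5,7-bis(methoxymethoxy)-8-(3-methylbut-2-en-1-yl)-4H-chromen-4-one F6, and brief treatment with HCl in MeOH at 40 °C would remove the acetals to give 25.

2. Step 9 (siloxyacetylene).
- What may go wrong: monolithium acetylide may disproportionate to the insoluble dilithium compound before oxidation is complete. Silylation may occur at carbon instead of oxygen and give the silylketene. The volatile, acid-sensitive product may be lost on isolation.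
- Fallback (leaves the route at 16, returns at 25): the silyl ynol ether is replaced by an alkyl ynol ether whose alkyl group also leaves with fluoride.
  - 2-(Trimethylsilyl)ethanol and trichloroethylene (KH, THF) give (E)-[2-(1,2-dichlorovinyloxy)ethyl]trimethylsilane F7.
  - n-BuLi (−78 → −40 °C) and then MeOH give [2-(ethynyloxy)ethyl]trimethylsilane F8; this is the dichlorovinyl ether route to alkoxyacetylenes.
  - Irradiation of 16 with F8 under the conditions of step 10 should give 5-hydroxy-2-[2,2-dimethyl-8-(triisopropylsilyloxy)-2H-chromen-6-yl]-8-(3-methylbut-2-en-1-yl)-7-[2-(trimethylsilyl)ethoxy]-4H-chromen-4-one F9.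
  - Bu4NF in DMF at 60 °C should remove both the silyl ether and the 2-(trimethylsilyl)ethyl ether to give 25.

3. Step 7 (ketone from the Weinreb amide).
- What may go wrong: the Grignard reagent may add to the pyranone carbonyl or in conjugate fashion to C2 or C6 of the ring, and the tetrahedral intermediate may collapse early and allow a second addition.
- Fallback (sets out from 10, returns at 14): acylation of an organozinc reagent, which does not add to pyranones.
  - 10 is hydrolysed with Me3SnOH (ClCH2CH2Cl, 80 °C) to 6-[2,2-dimethyl-8-(triisopropylsilyloxy)-2H-chromen-6-yl]-4-oxo-4H-pyran-2-carboxylic acid F10.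
  - (COCl)2 and catalytic DMF convert it into 6-[2,2-dimethyl-8-(triisopropylsilyloxy)-2H-chromen-6-yl]-4-oxo-4H-pyran-2-carbonyl chloride F11.
  - Coupling with (4-methylpent-3-en-1-yl)zinc bromide F12 (from 12, Zn, LiCl, THF) under catalysis by Pd(PPh3)4, a zerovalent palladium complex (Negishi acylation), should give 14.

**Further compounds**

F1 | step 10 | 3-hydroxy-4-(2-methylbut-3-yn-2-yloxy)benzaldehyde | O=Cc1ccc(OC(C)(C)C#C)c(O)c1
F2 | step 10 | 8-hydroxy-2,2-dimethyl-2H-chromene-6-carbaldehyde | O=Cc1cc(O)c2c(c1)C=CC(C)(C)O2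
F3 | step 10 | 1-[2,4,6-trihydroxy-3-(3-methylbut-2-en-1-yl)phenyl]ethanone | CC(=O)c1c(O)cc(O)c(CC=C(C)C)c1O
F4 | step 10 | 1-[2-hydroxy-4,6-bis(methoxymethoxy)-3-(3-methylbut-2-en-1-yl)phenyl]ethanone | CC(=O)c1c(OCOC)cc(OCOC)c(CC=C(C)C)c1O
F5 | step 10 | (E)-1-[2-hydroxy-4,6-bis(methoxymethoxy)-3-(3-methylbut-2-en-1-yl)phenyl]-3-(8-hydroxy-2,2-dimethyl-2H-chromen-6-yl)prop-2-en-1-one | O=C(/C=C/c1cc(O)c2c(c1)C=CC(C)(C)O2)c1c(OCOC)cc(OCOC)c(CC=C(C)C)c1O
F6 | step 10 | 2-(8-hydroxy-2,2-dimethyl-2H-chromen-6-yl)-5,7-bis(methoxymethoxy)-8-(3-methylbut-2-en-1-yl)-4H-chromen-4-one | CC(C)=CCc1c(OCOC)cc(OCOC)c2c(=O)cc(-c3cc(O)c4c(c3)C=CC(C)(C)O4)oc12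
F7 | step 9 | (E)-[2-(1,2-dichlorovinyloxy)ethyl]trimethylsilane | C[Si](C)(C)CCO/C(Cl)=C\Cl
F8 | step 9 | [2-(ethynyloxy)ethyl]trimethylsilane | C#COCC[Si](C)(C)C
F9 | step 9 | 5-hydroxy-2-[2,2-dimethyl-8-(triisopropylsilyloxy)-2H-chromen-6-yl]-8-(3-methylbut-2-en-1-yl)-7-[2-(trimethylsilyl)ethoxy]-4H-chromen-4-one | CC(C)=CCc1c(OCC[Si](C)(C)C)cc(O)c2c(=O)cc(-c3cc(O[Si](C(C)C)(C(C)C)C(C)C)c4c(c3)C=CC(C)(C)O4)oc12
F10 | step 7 | 6-[2,2-dimethyl-8-(triisopropylsilyloxy)-2H-chromen-6-yl]-4-oxo-4H-pyran-2-carboxylic acid | OC(=O)c1cc(=O)cc(-c2cc(O[Si](C(C)C)(C(C)C)C(C)C)c3c(c2)C=CC(C)(C)O3)o1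
F11 | step 7 | 6-[2,2-dimethyl-8-(triisopropylsilyloxy)-2H-chromen-6-yl]-4-oxo-4H-pyran-2-carbonyl chloride | ClC(=O)c1cc(=O)cc(-c2cc(O[Si](C(C)C)(C(C)C)C(C)C)c3c(c2)C=CC(C)(C)O3)o1
F12 | step 7 | (4-methylpent-3-en-1-yl)zinc bromide | CC(C)=CCC[Zn]Br
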